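**Your number.** I looked. You wanted the share of L at 3.0 h for the north, west, south-east and north-west flasks, and here is what I had to go on.

| flask | J | remark | time |
|---|---|---|---|
| dusk | 0.051 M | run made earlier |  |
| dawn | 0.18 M | run made earlier |  |
| north | 0.060 M |  | 3.0 h |
| west | 0.10 M |  | 3.0 h |
| south-east | 0.15 M |  | 3.0 h |
| north-west | 0.25 M |  | 3.0 h |

| run | time / h | L / % | E / % |
|---|---|---|---|
| dusk | 0.833 | 45.8 | 1.1 |
| dusk | 1.50 | 44.9 | 1.9 |
| dusk | 2.50 | 42.6 | 2.1 |
| dusk | 3.00 | 41.5 | 1.6 |
| dawn | 0.250 | 25.4 | 0.5 |
| dawn | 0.500 | 38.8 | 3.0 |
| dawn | 1.33 | 44.9 | 6.4 |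
| dawn | 3.00 | 41.5 | 7.6 |

(each reading ± 0.5 percentage points)

- percentages count the J that a species holds: one E counts as two
- steps thought possible: J -> L; L <-> Q; X -> Q; J + X -> E; J -> X
- "hardly changes" means that all values lie within two and a half points (for a concentration: within two and a half percent of the largest)

* share of L in all that became L or E for north, west, south-east, north-west, in this order
* how that number moves from the first to the last of them (rises all the way / hardly changes / falls, then rises / falls all the way / rises, then falls)

**The readings.** At 3.00 h, L read 41.5% in the dusk run and 41.5% in the dawn run, although dawn was charged 3.53 times as strongly. E, by contrast, read 1.6% in dusk and 7.6% in dawn. So I treated the L yield as independent of the charge and looked for the charge in E.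

**The E slope.** I integrated the rate of E in closed form. I let c(J) fall exponentially and c(X) grow as a fixed part of the J spent. The integral of c(J)·c(X) then goes as the square of the charge, and E as a fraction of the charge goes as the charge itself. That gave me one number to carry, the E slope, the fraction of the charge found in E per molar of J charged: 0.422 M⁻¹, read from dawn with its scatter of 0.5 percentage points. Applied to dusk, it gave 2.15%, and dusk read 2.1% and 1.6% at its last two times.

**My row.** I took the share of L, the selectivity, as L/(L + E), with L held at 41.5% and E from the slope. That gave 94.2%, 90.8%, 86.8% and 79.7%. Your forecast gave 94.3%, 90.6%, 86.5% and 79.8%, which falls all the way, reasoning that “its yield scales with concentration”. Its row differs from mine: for north-west it took E as 10.2 and L as 40.3, where I had 10.6% and 41.5%.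

**The flasks.** The simulation gave 94.4%, 91.2%, 87.7% and 81.9%; the share falls all the way.

    J → L (k = 1.40 h⁻¹)
    L ⇌ Q (K = 0.910, k = 0.600 h⁻¹)
    X → Q (k = 0.120 h⁻¹)
    J + X → E (k = 3.20 M⁻¹ h⁻¹)
    J → X (k = 0.550 h⁻¹)

At north the slope gives 2.53% of E, and that flask held 2.47% at 3.00 h. At north-west the slope gives 10.6%, more than the 8.82% of E that stood there at 3.00 h, where the measured fraction per molar was 0.353 M⁻¹.

The runs are simulated for substances that don't exist; noise was put on by code.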